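## Retrosynthetic overview

1. Last bond: the ester C–O between an epoxyquinone-monoketal allylic alcohol and a (R)-mevalonolactone-derived HMG half-ester; ketal and PMB ester are removed together at the end.
2. Epoxide: hydroxyl-directed, tartrate-mediated nucleophilic epoxidation of a quinone monoketal made by PhI(OAc)2/MeOH oxidation of a p-methoxyphenol; ketal placement fixes which C=C is epoxidised.
3. C11–aryl bond: sp3–sp2 Negishi coupling of albicanylzinc iodide with 4-bromo-2-methoxy-5-(methoxymethoxy)benzaldehyde.
4. Albicanyl iodide from (+)-sclareolide: lactol, alkoxy-radical excision of C12, exo-selective dehydration.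
5. Ring order: the trans-decalin and its three stereocentres come intact from the chiral pool; the arene is dearomatised to the dienone; the oxirane is the only ring formed, late.

Assumptions:
- (+)-Sclareolide, 5-hydroxy-2-methoxybenzaldehyde and (R)-(−)-mevalonolactone are taken as commercial.
- L-(+)-DIPT is assumed to give the (1R,6S) epoxide in Step 11; I could not confirm the sense of induction. Because 12 is enantiopure the two epoxides are separable diastereomers, so 13 is checked and D-DIPT substituted if the sense is reversed.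

Abbreviation: Alb-CH2 = [(1S,4aS,8aS)-5,5,8a-trimethyl-2-methylidenedecahydronaphthalen-1-yl]methyl (drim-8(12)-en-11-yl).

## Route

**Step 1**
Reactants: 1, (+)-sclareolide
Product: 2, sclareolide lactol (anomer mixture)
Conditions: DIBAL-H, CH2Cl2, −78 °C
Reagents that add atoms: none
Why: Partial reduction of a γ-lactone with DIBAL-H stops at the lactol at low temperature; no stereocentre is touched.

**Step 2**
Reactants: 2
Product: 3, 8α-formyloxy-11-iododrimane
Conditions: PhI(OAc)2, I2, CH2Cl2, hν, rt
Reagents that add atoms: iodine, II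
Why: Suárez hypoiodite fragmentation: the anomeric alkoxy radical β-cleaves C11–C12, iodine traps the C11 radical and C12 remains as the C8 formate, so all ring stereocentres are retained.

**Step 3**
Reactants: 3
Product: 4, 11-iododriman-8α-ol
Conditions: K2CO3, MeOH, 0 °C
Reagents that add atoms: none
Why: Formate methanolysis (transesterification) is fast under mild base; cold, dilute conditions avoid oxetane formation from the γ-iodo alkoxide.

**Step 4**
Reactants: 4
Product: 5, albicanyl iodide
Conditions: SOCl2, pyridine, CH2Cl2, −78 °C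
Reagents that add atoms: none
Why: E2 dehydration via the chlorosulfite: the equatorial 8α leaving group has no anti-periplanar ring hydrogen, so a C12 methyl proton is removed and the exocyclic alkene forms (Hofmann-type); C9 is not epimerised.

**Step 5**
Reactants: 6, 5-hydroxy-2-methoxybenzaldehyde
Product: 7, 2-methoxy-5-(methoxymethoxy)benzaldehyde
Conditions: MOMCl, i-Pr2NEt, CH2Cl2, 0 °C to rt
Reagents that add atoms: chloromethyl methyl ether, COCCl
Why: Phenol O-alkylation (MOM protection) gives an alkoxy director for bromination and a phenol mask that survives the organozinc.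

**Step 6**
Reactants: 7
Product: 8, 4-bromo-2-methoxy-5-(methoxymethoxy)benzaldehyde
Conditions: NBS, DMF, rt, dark
Reagents that add atoms: N-bromosuccinimide, O=C1CCC(=O)N1Br
Why: Electrophilic aromatic bromination goes ortho to the 5-alkoxy group (the 2-OMe is deactivated by conjugation to CHO) at the unhindered C4, as for 2,5-dimethoxybenzaldehyde.

**Step 7**
Reactants: 5 and 8
Product: 9, 4-(Alb-CH2)-2-methoxy-5-(methoxymethoxy)benzaldehyde
Conditions: 5, Zn dust (TMSCl/BrCH2CH2Br-activated), LiCl, THF, 45 °C; then 8, Pd(OAc)2 (4 mol %), SPhos (8 mol %), THF, rt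
Reagents that add atoms: none
Why: Negishi sp3–sp2 cross-coupling: the alkylzinc tolerates ArCHO and MOM, and the bulky biarylphosphine makes reductive elimination outrun β-hydride elimination; C9 is not involved.

**Step 8**
Reactants: 9
Product: 10, 4-(Alb-CH2)-5-hydroxy-2-methoxybenzaldehyde
Conditions: PPTS, t-BuOH, 80 °C
Reagents that add atoms: none
Why: Mild acid-catalysed acetal cleavage of the phenolic MOM ether; it is done at the aldehyde stage so no electron-rich benzylic alcohol sees acid.

**Step 9**
Reactants: 10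
Product: 11, 5-(hydroxymethyl)-4-methoxy-2-(Alb-CH2)phenol
Conditions: NaBH4, MeOH/THF, 0 °C
Reagents that add atoms: none
Why: Chemoselective hydride reduction of the aryl aldehyde; the alkene and phenol are inert.

**Step 10**
Reactants: 11
Product: 12, 5-(hydroxymethyl)-4,4-dimethoxy-2-(Alb-CH2)cyclohexa-2,5-dien-1-one
Conditions: PhI(OAc)2, MeOH, 0 °C
Reagents that add atoms: methanol, CO
Why: Hypervalent-iodine oxidative dearomatisation of a p-methoxyphenol gives the p-quinone monoketal, with C=O at the former phenol carbon (next to the terpenyl-bearing carbon) and the ketal next to the CH2OH carbon.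

**Step 11**
Reactants: 12
Product: 13, (1R,6S)-4-(hydroxymethyl)-5,5-dimethoxy-1-(Alb-CH2)-7-oxabicyclo[4.1.0]hept-3-en-2-one
Conditions: Ph3COOH, NaHMDS, L-(+)-DIPT, 4 Å MS, toluene, −65 °C
Reagents that add atoms: trityl hydroperoxide, OOC(c1ccccc1)(c1ccccc1)c1ccccc1
Why: Tartrate-mediated nucleophilic (Weitz–Scheffer-type) epoxidation: peroxide adds only to the α-substituted, β-unsubstituted C2=C3 bond, delivered through the sodium alkoxide of the neighbouring CH2OH, and the tartrate selects the face, setting both cis epoxide centres at once.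

**Step 12**
Reactants: 14, (R)-(−)-mevalonolactone
Product: 15, 4-methoxybenzyl (3R)-3,5-dihydroxy-3-methylpentanoate (used at once)
Conditions: KOH (1.0 equiv), H2O, rt; concentrate; PMBCl, Bu4NI (cat.), DMF, rt
Reagents that add atoms: water (as hydroxide), O; 4-methoxybenzyl chloride, COc1ccc(CCl)cc1
Why: Saponification opens the lactone and SN2 O-alkylation of the carboxylate caps the original carboxyl as a PMB ester; the quaternary centre is untouched.

**Step 13**
Reactants: 15
Product: 16, (3R)-3-hydroxy-5-[(4-methoxybenzyl)oxy]-3-methyl-5-oxopentanoic acid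
Conditions: TEMPO (cat.), PhI(OAc)2, MeCN/H2O (1:1), rt
Reagents that add atoms: water, O
Why: TEMPO/BAIB oxidation takes the primary alcohol to the acid while the tertiary alcohol is inert; making mevalonate C5 the carboxyl to be esterified maps the (R)-mevalonate centre onto the (S) centre of the target.

**Step 14**
Reactants: 13 and 16
Product: 17, mixed diester: the CH2OH of 13 esterified by the free carboxyl of 16 (PMB ester and tertiary OH intact)
Conditions: EDC·HCl, DMAP (cat.), CH2Cl2, 0 °C to rt
Reagents that add atoms: none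
Why: Steglich esterification acylates the primary allylic alcohol; the hindered tertiary hydroxyl of 16 does not compete, and the ketal keeps the ring less electrophilic than the free epoxyquinone.

**Step 15**
Reactants: 17
Product: 18, 4'-oxomacrophorin D
Conditions: TFA/CH2Cl2/H2O (20:80:2), anisole, 0 °C
Reagents that add atoms: water, O
Why: One acidolysis cleaves the PMB ester (cation scavenged by anisole) and hydrolyses the dimethyl ketal to reveal the epoxyquinone; no stereocentre is affected.

## Compound list

1 | (+)-sclareolide, (3aR,5aS,9aS,9bR)-3a,6,6,9a-tetramethyldecahydronaphtho[2,1-b]furan-2(1H)-one | C[C@@]12CC[C@H]3C(C)(C)CCC[C@]3(C)[C@H]1CC(=O)O2 | starting material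
2 | sclareolide lactol (anomer mixture) | C[C@@]12CC[C@H]3C(C)(C)CCC[C@]3(C)[C@H]1CC(O)O2 | intermediate
3 | (1R,2R,4aS,8aS)-1-(iodomethyl)-2,5,5,8a-tetramethyldecahydronaphthalen-2-yl formate | C[C@@]1(OC=O)CC[C@H]2C(C)(C)CCC[C@]2(C)[C@H]1CI | intermediate
4 | (1R,2R,4aS,8aS)-1-(iodomethyl)-2,5,5,8a-tetramethyldecahydronaphthalen-2-ol | C[C@@]1(O)CC[C@H]2C(C)(C)CCC[C@]2(C)[C@H]1CI | intermediate
5 | albicanyl iodide, (1S,4aS,8aS)-1-(iodomethyl)-5,5,8a-trimethyl-2-methylidenedecahydronaphthalene | C=C1CC[C@H]2C(C)(C)CCC[C@]2(C)[C@H]1CI | intermediate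
6 | 5-hydroxy-2-methoxybenzaldehyde | COc1ccc(O)cc1C=O | starting material
7 | 2-methoxy-5-(methoxymethoxy)benzaldehyde | COCOc1ccc(OC)c(C=O)c1 | intermediate
8 | 4-bromo-2-methoxy-5-(methoxymethoxy)benzaldehyde | COCOc1cc(C=O)c(OC)cc1Br | intermediate
9 | 4-(Alb-CH2)-2-methoxy-5-(methoxymethoxy)benzaldehyde | C=C1CC[C@H]2C(C)(C)CCC[C@]2(C)[C@H]1Cc1cc(OC)c(C=O)cc1OCOC | intermediate
10 | 4-(Alb-CH2)-5-hydroxy-2-methoxybenzaldehyde | C=C1CC[C@H]2C(C)(C)CCC[C@]2(C)[C@H]1Cc1cc(OC)c(C=O)cc1O | intermediate
11 | 5-(hydroxymethyl)-4-methoxy-2-(Alb-CH2)phenol | C=C1CC[C@H]2C(C)(C)CCC[C@]2(C)[C@H]1Cc1cc(OC)c(CO)cc1O | intermediate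
12 | 5-(hydroxymethyl)-4,4-dimethoxy-2-(Alb-CH2)cyclohexa-2,5-dien-1-one | C=C1CC[C@H]2C(C)(C)CCC[C@]2(C)[C@H]1CC1=CC(OC)(OC)C(CO)=CC1=O | intermediate
13 | (1R,6S)-4-(hydroxymethyl)-5,5-dimethoxy-1-(Alb-CH2)-7-oxabicyclo[4.1.0]hept-3-en-2-one | C=C1CC[C@H]2C(C)(C)CCC[C@]2(C)[C@H]1C[C@@]12O[C@@H]1C(OC)(OC)C(CO)=CC2=O | intermediate
14 | (R)-(−)-mevalonolactone, (4R)-4-hydroxy-4-methyloxan-2-one | C[C@@]1(O)CCOC(=O)C1 | starting material
15 | 4-methoxybenzyl (3R)-3,5-dihydroxy-3-methylpentanoate | OCC[C@@](C)(O)CC(=O)OCc1ccc(OC)cc1 | intermediate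
16 | (3R)-3-hydroxy-5-[(4-methoxybenzyl)oxy]-3-methyl-5-oxopentanoic acid | OC(=O)C[C@@](C)(O)CC(=O)OCc1ccc(OC)cc1 | intermediate
17 | (3S)-3-hydroxy-3-methylpentanedioate mixed diester: one ester to the CH2O of the (1R,6S)-epoxy-monoketal enone of 13, the other a 4-methoxybenzyl ester | C=C1CC[C@H]2C(C)(C)CCC[C@]2(C)[C@H]1C[C@@]12O[C@@H]1C(OC)(OC)C(COC(=O)C[C@@](C)(O)CC(=O)OCc1ccc(OC)cc1)=CC2=O | intermediate
18 | 4'-oxomacrophorin D: (3S)-3-hydroxy-3-methylpentanedioic acid mono ester of [(1R,6S)-2,5-dioxo-1-(Alb-CH2)-7-oxabicyclo[4.1.0]hept-3-en-4-yl]methanol | C=C1CC[C@H]2C(C)(C)CCC[C@]2(C)[C@H]1C[C@@]12O[C@@H]1C(=O)C(COC(=O)C[C@@](C)(O)CC(=O)O)=CC2=O | target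

## Summary

Total steps: 15.
Longest linear sequence: 11 steps (Steps 1–4, 7–11, 14, 15 from (+)-sclareolide).

Three steps most likely to fail, with fallbacks:

1. **Step 7 (Negishi coupling).** The β-branched homoallylic zinc reagent may suffer β-hydride elimination or protodezincation. Fallback: reverse the polarity. Add the aryllithium from a CH2OTBS analogue of 8 to albicanal (drim-8(12)-en-11-al), then remove the benzylic hydroxyl by Barton–McCombie deoxygenation.
2. **Step 11 (epoxidation).** Face selectivity and the tartrate sense are unverified. Fallback: switch from reagent to auxiliary control. Transketalise 12 with a C2-symmetric pentane-2,4-diol, epoxidise with Ph3COOK under substrate control, and separate the diastereomers.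
3. **Step 15 (global acidolysis).** The exocyclic alkene may isomerise or the epoxyquinone may degrade in TFA. Fallback: unmask the ketal of 13 first with K10 clay to give 4'-oxomacrophorin A, then install the side chain without any protecting group by cinchona-catalysed desymmetrising opening of 3-hydroxy-3-methylglutaric anhydride with that alcohol.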